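The target is the S enantiomer of 3,4-dehydro-δ-tocotrienol. The route rests on cutting the O1–C2 bond and then the C3=C4 bond of the 2H-pyran ring. C2 carries O1, a methyl group, the C3=C4 alkene and the all-E homofarnesyl chain, which is the pattern of the tertiary terminus of an (E,E,E)-geranylgeranyl π-allyl unit captured by a phenol oxygen. A palladium-catalysed asymmetric allylic etherification therefore joins the arene to the C20 chain and sets the only stereocentre (C2, S) in one operation. It leaves a vinyl group that ring-closing metathesis with an ortho styrene turns into C3=C4. The precursors are a monosilylated 2-methyl-6-vinylhydroquinone with one free hydroxyl and geranylgeranyl methyl carbonate.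

Key step: step 5

The DACH-phenyl ligand is used as the enantiomer that delivers the S ether from the 2E carbonate; a pilot run with chiral HPLC at the stage of 9 checks the sense.

Step 1
Reactants: 1 methylhydroquinone (2-methylbenzene-1,4-diol)
Product: 2 2-methyl-4-(triisopropylsilyloxy)phenol
Conditions: TIPSCl (1.0 equiv, added slowly to 1.3 equiv of 1), imidazole (2.5 equiv), DMF, −20 to 0 °C; chromatography
Reagents that add atoms: triisopropylsilyl chloride, CC(C)[Si](Cl)(C(C)C)C(C)C
Why: Silyl ether formation with a bulky chlorosilane should favour the hydroxyl without an ortho substituent over the one beside the methyl group, and keeping the silane limiting holds double silylation down.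

Step 2
Reactants: 2 2-methyl-4-(triisopropylsilyloxy)phenol
Product: 4 2-hydroxy-3-methyl-5-(triisopropylsilyloxy)benzaldehyde, via hydroxymethyl phenol 3 (not isolated)
Conditions: MgCl2 (2 equiv), Et3N (4 equiv), (CH2O)n (6 equiv), MeCN, reflux; cold 1 M HCl work-up
Reagents that add atoms: paraformaldehyde (formaldehyde source), C=O
Why: Casnati–Skattebøl ortho-formylation: the magnesium phenoxide delivers formaldehyde to the only free ortho position (the para position is blocked by the silyloxy group) to give salicyl alcohol 3, which a second formaldehyde oxidises by hydride transfer to the aldehyde carbon that becomes C4.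

Step 3
Reactants: 4 2-hydroxy-3-methyl-5-(triisopropylsilyloxy)benzaldehyde
Product: 5 2-methyl-4-(triisopropylsilyloxy)-6-vinylphenol
Conditions: Ph3PCH3Br (2.6 equiv), KOtBu (2.5 equiv), THF, 0 °C to rt; NH4Cl quench; fast chromatography, kept cold with a trace of BHT and used soon
Reagents that add atoms: methyltriphenylphosphonium bromide, C[P+](c1ccccc1)(c1ccccc1)c1ccccc1.[Br-]
Why: Wittig methylenation, in which the first equivalent of ylide only deprotonates the phenol and the excess olefinates the phenoxide aldehyde, an established way to 2-vinylphenols; the aryl silyl ether is inert to the ylide.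

Step 4
Reactants: 6 (2E,6E,10E)-geranylgeraniol (all-E material, geometric purity checked before use)
Product: 7 (2E,6E,10E)-geranylgeranyl methyl carbonate
Conditions: ClCO2Me (1.5 equiv), pyridine (3 equiv), CH2Cl2, 0 °C
Reagents that add atoms: methyl chloroformate, COC(=O)Cl
Why: Acylation of the primary allylic alcohol under basic conditions gives the carbonate without disturbing the C2=C3 geometry, on which the stereochemical outcome of step 5 depends.

Step 5
Reactants: 5 2-methyl-4-(triisopropylsilyloxy)-6-vinylphenol; 7 (2E,6E,10E)-geranylgeranyl methyl carbonate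
Product: 8 triisopropyl{3-methyl-4-[((3S,6E,10E)-3,7,11,15-tetramethylhexadeca-1,6,10,14-tetraen-3-yl)oxy]-5-vinylphenoxy}silane, the (S)-configured tertiary aryl allyl ether
Conditions: Pd2(dba)3·CHCl3 (2 mol %), DACH-phenyl Trost ligand, N,N'-(trans-cyclohexane-1,2-diyl)bis[2-(diphenylphosphino)benzamide] (6 mol %, antipode chosen to give the S ether), 5 (1.2 equiv), degassed CH2Cl2 (0.1 M), 0 °C to rt, stopped as soon as 7 is consumed; kept below 40 °C and free of acid afterwards
Reagents that add atoms: none
Why: The zerovalent palladium–ligand complex ionises the primary carbonate of 7 with loss of CO2 to the syn π-allyl complex that retains the E geometry, the methoxide set free deprotonates 5, and the phenoxide attacks the tertiary allyl terminus on the face away from the metal to form the O1–C2 bond. The closest known reaction type is the Trost asymmetric allylic alkylation of phenols with geranyl-type methyl carbonates, which gives tertiary aryl allyl ethers. No ring is closed here; the ether only places the styrene and the new vinyl group within reach of each other for step 6. The new stereocentre C2 (S) is controlled by the chiral pocket of the ligand, which selects one face of the E-configured allyl terminus, provided the phenoxide attacks faster than the syn and anti complexes interconvert. The step needs branched over linear regioselectivity and one allyl face: the greater positive charge at the disubstituted terminus and the ligand pocket direct the oxygen to C2, the 2E purity of 7 fixes the sense (the 2Z isomer would lead to the mirror-image ether), and the substituted ortho and para positions of 5 exclude C-allylation. The electron-rich phenoxide is a poor leaving group, so re-ionisation of 8 to the linear ether should stay slow if the reaction is stopped at full conversion.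

Step 6
Reactants: 8 (S)-configured tertiary aryl allyl ether
Product: 9 triisopropyl{[(2S)-2,8-dimethyl-2-((3E,7E)-4,8,12-trimethyltrideca-3,7,11-trienyl)-2H-chromen-6-yl]oxy}silane
Conditions: second-generation Grubbs catalyst RuCl2(=CHPh)(PCy3)(H2IMes) (5 mol %), CH2Cl2 (0.005 M), 25–40 °C, argon sparge to remove ethylene; ethyl vinyl ether quench
Reagents that add atoms: none
Why: Ring-closing metathesis of a 2-vinylphenyl allyl ether: the ruthenium carbene should load on the unhindered styrene and close onto the vinyl group at C2 to give the six-membered 2H-pyran ring with loss of ethylene, faster than it engages the trisubstituted chain alkenes at high dilution; C2 takes no part.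

Step 7
Reactants: 9 (2S)-silyl chromene
Product: 10 (2S)-2,8-dimethyl-2-[(3E,7E)-4,8,12-trimethyltrideca-3,7,11-trien-1-yl]-2H-chromen-6-ol (target)
Conditions: Bu4NF (1.2 equiv), AcOH (1.2 equiv), THF, 0 °C, argon; degassed work-up and chromatography
Reagents that add atoms: none
Why: Fluoride cleavage of the aryl silyl ether, with acetic acid keeping the phenol protonated so that the air-sensitive 6-hydroxychromene is neither oxidised nor ring-opened; C2 is untouched.

Compound list
1 | methylhydroquinone (2-methylbenzene-1,4-diol) | Cc1cc(O)ccc1O | starting material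
2 | 2-methyl-4-(triisopropylsilyloxy)phenol | Cc1cc(O[Si](C(C)C)(C(C)C)C(C)C)ccc1O | intermediate
3 | 2-(hydroxymethyl)-6-methyl-4-(triisopropylsilyloxy)phenol | Cc1cc(O[Si](C(C)C)(C(C)C)C(C)C)cc(CO)c1O | intermediate (not isolated)
4 | 2-hydroxy-3-methyl-5-(triisopropylsilyloxy)benzaldehyde | Cc1cc(O[Si](C(C)C)(C(C)C)C(C)C)cc(C=O)c1O | intermediate
5 | 2-methyl-4-(triisopropylsilyloxy)-6-vinylphenol | Cc1cc(O[Si](C(C)C)(C(C)C)C(C)C)cc(C=C)c1O | intermediate
6 | (2E,6E,10E)-geranylgeraniol | CC(C)=CCC/C(C)=C/CC/C(C)=C/CC/C(C)=C/CO | starting material
7 | (2E,6E,10E)-geranylgeranyl methyl carbonate | CC(C)=CCC/C(C)=C/CC/C(C)=C/CC/C(C)=C/COC(=O)OC | intermediate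
8 | triisopropyl{3-methyl-4-[((3S,6E,10E)-3,7,11,15-tetramethylhexadeca-1,6,10,14-tetraen-3-yl)oxy]-5-vinylphenoxy}silane | CC(C)=CCC/C(C)=C/CC/C(C)=C/CC[C@@](C)(C=C)Oc1c(C)cc(O[Si](C(C)C)(C(C)C)C(C)C)cc1C=C | intermediate
9 | triisopropyl{[(2S)-2,8-dimethyl-2-((3E,7E)-4,8,12-trimethyltrideca-3,7,11-trienyl)-2H-chromen-6-yl]oxy}silane | CC(C)=CCC/C(C)=C/CC/C(C)=C/CC[C@@]1(C)C=Cc2cc(O[Si](C(C)C)(C(C)C)C(C)C)cc(C)c2O1 | intermediate
10 | (2S)-2,8-dimethyl-2-[(3E,7E)-4,8,12-trimethyltrideca-3,7,11-trien-1-yl]-2H-chromen-6-ol | CC(C)=CCC/C(C)=C/CC/C(C)=C/CC[C@@]1(C)C=Cc2cc(O)cc(C)c2O1 | target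

Total step count: 7.
Longest linear sequence: 6 steps (1 → 2 → 4 → 5 → 8 → 9 → 10); the carbonate branch (6 → 7) adds one step.

Steps most likely to fail

Step 5. The hindered 2,6-disubstituted phenoxide may attack the unsubstituted allyl terminus, or select the face of the tertiary terminus poorly, so that linear ether or ether of low enantiomeric purity results. The fallback sets out from 2 and 6, bypasses both the etherification and the metathesis, and comes back at 9. Alcohol 6 would be oxidised with MnO2 (CH2Cl2, rt) to (2E,6E,10E)-geranylgeranial F1. F1 and phenol 2 would be condensed with PhB(OH)2 and acetic acid in toluene at reflux with removal of water; the ortho-quinone methide formed at the free ortho position closes by oxa-6π electrocyclisation to the racemic silyl chromene F2. Preparative HPLC on a chiral stationary phase would then give the S enantiomer, which is 9, and step 7 follows.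

Step 6. The ruthenium carbene may react with the trisubstituted alkene nearest to C2 (five-membered closure with loss of the chain) or cross-metathesise the chain instead of closing the pyran ring. The fallback sets out from 2 and 7, closes the ring without metathesis and comes back at 9. Phenol 2 would be brominated at its only free ortho position (NBS, CH2Cl2, 0 °C) to 2-bromo-6-methyl-4-(triisopropylsilyloxy)phenol F3. F3 and 7 would be joined under the conditions of step 5 to the (S)-configured bromoaryl allyl ether F4. The vinyl group of F4 would be hydroborated with 9-BBN (THF, rt), which is far slower on trisubstituted alkenes, to the B-alkyl-9-BBN adduct F5. F5 is not isolated and would be cyclised by intramolecular B-alkyl Suzuki–Miyaura coupling (Pd(dppf)Cl2, K3PO4, THF/DMF/H2O, 60 °C) to the (S)-chroman silyl ether F6. Dehydrogenation of F6 at C3–C4 with DDQ (dioxane, 80 °C) would give 9.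

Step 1. The two hydroxyls may be discriminated too weakly, so that the regioisomeric monosilyl ether and the bis-silyl ether form and are hard to separate. The fallback sets out from no compound of the route: 1 is replaced by commercial 4-hydroxy-2-methylbenzaldehyde F7, whose substitution pattern fixes the regiochemistry, and it comes back at 2. F7 would be silylated (TIPSCl, imidazole, DMF, rt) to 2-methyl-4-(triisopropylsilyloxy)benzaldehyde F8. Baeyer–Villiger oxidation of F8 (mCPBA, NaHCO3, CH2Cl2, 0 °C to rt; aryl migration in the electron-rich aldehyde) would give 2-methyl-4-(triisopropylsilyloxy)phenyl formate F9. Mild methanolysis of F9 (KHCO3, MeOH, 0 °C) would give 2.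

Further compounds
F1 | step 5 | (2E,6E,10E)-geranylgeranial | CC(C)=CCC/C(C)=C/CC/C(C)=C/CC/C(C)=C/C=O
F2 | step 5 | racemic triisopropyl{[2,8-dimethyl-2-((3E,7E)-4,8,12-trimethyltrideca-3,7,11-trienyl)-2H-chromen-6-yl]oxy}silane | CC(C)=CCC/C(C)=C/CC/C(C)=C/CCC1(C)C=Cc2cc(O[Si](C(C)C)(C(C)C)C(C)C)cc(C)c2O1
F3 | step 6 | 2-bromo-6-methyl-4-(triisopropylsilyloxy)phenol | Cc1cc(O[Si](C(C)C)(C(C)C)C(C)C)cc(Br)c1O
F4 | step 6 | {3-bromo-5-methyl-4-[((3S,6E,10E)-3,7,11,15-tetramethylhexadeca-1,6,10,14-tetraen-3-yl)oxy]phenoxy}triisopropylsilane | CC(C)=CCC/C(C)=C/CC/C(C)=C/CC[C@@](C)(C=C)Oc1c(C)cc(O[Si](C(C)C)(C(C)C)C(C)C)cc1Br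
F5 | step 6 | B-alkyl-9-BBN adduct of F4 (boron on the former vinyl terminus, configuration at C2 unchanged) | CC(C)=CCC/C(C)=C/CC/C(C)=C/CC[C@@](C)(CCB1C2CCCC1CCC2)Oc1c(C)cc(O[Si](C(C)C)(C(C)C)C(C)C)cc1Br
F6 | step 6 | triisopropyl{[(2S)-2,8-dimethyl-2-((3E,7E)-4,8,12-trimethyltrideca-3,7,11-trienyl)chroman-6-yl]oxy}silane | CC(C)=CCC/C(C)=C/CC/C(C)=C/CC[C@@]1(C)CCc2cc(O[Si](C(C)C)(C(C)C)C(C)C)cc(C)c2O1
F7 | step 1 | 4-hydroxy-2-methylbenzaldehyde | Cc1cc(O)ccc1C=O
F8 | step 1 | 2-methyl-4-(triisopropylsilyloxy)benzaldehyde | Cc1cc(O[Si](C(C)C)(C(C)C)C(C)C)ccc1C=O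
F9 | step 1 | 2-methyl-4-(triisopropylsilyloxy)phenyl formate | Cc1cc(O[Si](C(C)C)(C(C)C)C(C)C)ccc1OC=O
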